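**Plan**

- Retrosynthesis: the benzyl O–C bond on ring B is cut first. Ring A is then opened at C8–C8a (retro-6π, then retro-4π) to a 4-(4-oxopyran-3-yl)-2,3-dimethoxycyclobut-2-enone.
- The C4a–C5 bond (pyranone C5 to cyclobutenone C4) is cut as a Stille coupling, and the pyranone at O1–C6 and C3–C4 back to an aroyl chloride and a brominated 4-methoxybutenone.
- Forward: ring B is bought; ring C (4-pyranone, bromine already on C5) comes from enolate acylation and acid closure; the squarate-derived four-membered ring is attached at C5 through a stannane; ring A is formed last by thermal ring expansion; hydrogenolysis frees the B-ring phenol.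
- Enabling feature: C5(H)–C6(OMe)–C7(OMe)–C8(OH) of ring A is the CH–C(OMe)=C(OMe)–C=O unit of a 4-substituted 2,3-dimethoxycyclobutenone, and C4a=C8a is the C5=C6 bond of the pyranone. The single free hydroxyl among four contiguous oxygens is therefore the former ketene carbonyl.
- Stereochemistry: the target has no stereocentre. The only sp3 stereocentre on the route (C4 of cyclobutenones 13–15) is racemic and vanishes on aromatisation; the alkene geometry of 7–9 vanishes on pyranone closure.

Key step: step 10

Remark: the target is achiral (no stereocentre, no stereogenic double bond), so its constitution alone defines the single compound required.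

**Step 1**
Reactants: 1 3-hydroxy-4,5-dimethoxybenzoic acid
Product: 3 3-(benzyloxy)-4,5-dimethoxybenzoic acid, via benzyl ester 2 (not isolated)
Conditions: BnBr (2.4 equiv), K2CO3, acetone, reflux; concentrate; then NaOH, MeOH–H2O, 60 °C; HCl to pH 2
Reagents that add atoms: benzyl bromide, BrCc1ccccc1; sodium hydroxide, [Na+].[OH-]
Why: Williamson alkylation benzylates phenoxide and carboxylate alike, and saponification then cleaves only the benzyl ester, leaving the aryl benzyl ether in place.

**Step 2**
Reactants: 3 3-(benzyloxy)-4,5-dimethoxybenzoic acid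
Product: 4 3-(benzyloxy)-4,5-dimethoxybenzoyl chloride
Conditions: (COCl)2, cat. DMF, CH2Cl2, 0 °C → rt; evaporated and used crude
Reagents that add atoms: oxalyl chloride, O=C(Cl)C(=O)Cl
Why: Vilsmeier-catalysed acid chloride formation is mild enough for the aryl benzyl and methyl ethers and leaves only volatile by-products.

**Step 3**
Reactants: 5 (E)-4-methoxybut-3-en-2-one
Product: 7 (Z)-3-bromo-4-methoxybut-3-en-2-one, via dibromide 6 (not isolated)
Conditions: Br2, CH2Cl2, −78 °C; then Et3N, −78 → 0 °C
Reagents that add atoms: bromine, BrBr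
Why: Bromine addition to the enol ether double bond followed by base-induced loss of HBr (acidic α-H, labile α-bromo-ether bromide) is the standard α-halogenation of β-alkoxy enones and fixes the halogen on the future pyranone C5; the Z geometry is expected but irrelevant.

**Step 4**
Reactants: 7 (Z)-3-bromo-4-methoxybut-3-en-2-one (2.1 equiv); 4 3-(benzyloxy)-4,5-dimethoxybenzoyl chloride (1.0 equiv)
Product: 9 (Z)-1-[3-(benzyloxy)-4,5-dimethoxyphenyl]-4-bromo-5-methoxypent-4-ene-1,3-dione (largely enolised), via lithium enolate 8 (not isolated)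
Conditions: LiHMDS (2.1 equiv), THF, −78 °C; then 4, −78 → −40 °C; AcOH quench
Reagents that add atoms: none
Why: Kinetic enolisation of the methyl ketone and C-acylation by the aroyl chloride (Claisen-type acylation, established for the enolate of 4-methoxybut-3-en-2-one) gives the β-diketone, with the second equivalent of enolate absorbing its acidic proton; at −78 °C enolisation should far outrun any dehydrobromination.

**Step 5**
Reactants: 9 (Z)-1-[3-(benzyloxy)-4,5-dimethoxyphenyl]-4-bromo-5-methoxypent-4-ene-1,3-dione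
Product: 10 2-[3-(benzyloxy)-4,5-dimethoxyphenyl]-5-bromo-4H-pyran-4-one
Conditions: TFA (cat.), CH2Cl2, rt
Reagents that add atoms: none
Why: Acid-catalysed 6-endo conjugate addition of the aryl-ketone enol oxygen to the β-methoxy enone with loss of methanol (addition–elimination) is the standard closure of such diketones to 4-pyranones and places bromine unambiguously at C5.

**Step 6**
Reactants: 10 2-[3-(benzyloxy)-4,5-dimethoxyphenyl]-5-bromo-4H-pyran-4-one
Product: 11 2-[3-(benzyloxy)-4,5-dimethoxyphenyl]-5-(trimethylstannyl)-4H-pyran-4-one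
Conditions: Me3SnSnMe3, Pd(PPh3)4 (5 mol %), toluene, 100 °C; chromatography on Et3N-deactivated silica
Reagents that add atoms: hexamethylditin, C[Sn](C)(C)[Sn](C)(C)C
Why: Pd(0)-catalysed stannylation of a vinyl bromide with a distannane (oxidative addition, Sn–Sn transmetalation, reductive elimination) should be easy at the electron-poor α-bromo-enone C–Br bond.

**Step 7**
Reactants: 12 dimethyl squarate (3,4-dimethoxycyclobut-3-ene-1,2-dione)
Product: 13 4-hydroxy-2,3-dimethoxycyclobut-2-en-1-one (racemic)
Conditions: LiAlH(OtBu)3 (1.05 equiv), THF, −78 → −20 °C; Rochelle salt work-up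
Reagents that add atoms: none
Why: The bulky, mild hydride adds 1,2 to one of the two equivalent carbonyls and the aluminium alkoxide resists further reduction, a mono-reduction known for dialkyl squarates; the new centre is racemic and is not needed later.

**Step 8**
Reactants: 13 4-hydroxy-2,3-dimethoxycyclobut-2-en-1-one
Product: 14 4-chloro-2,3-dimethoxycyclobut-2-en-1-one (racemic)
Conditions: PPh3, CCl4, CH2Cl2, 0 °C → rt; short silica plug, used at once
Reagents that add atoms: carbon tetrachloride, ClC(Cl)(Cl)Cl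
Why: Appel chlorination through the alkoxyphosphonium chloride replaces the allylic, α-keto hydroxyl under neutral aprotic conditions, avoiding the protic acid that would convert 13 into methoxycyclobutenedione.

**Step 9**
Reactants: 11 2-[3-(benzyloxy)-4,5-dimethoxyphenyl]-5-(trimethylstannyl)-4H-pyran-4-one; 14 4-chloro-2,3-dimethoxycyclobut-2-en-1-one (1.3 equiv)
Product: 15 4-{6-[3-(benzyloxy)-4,5-dimethoxyphenyl]-4-oxo-4H-pyran-3-yl}-2,3-dimethoxycyclobut-2-en-1-one (racemic)
Conditions: Pd2(dba)3 (2.5 mol %), tri(2-furyl)phosphine (10 mol %), CuI (10 mol %), 1,4-dioxane, 40–45 °C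
Reagents that add atoms: none
Why: Stille cross-coupling of 4-chlorocyclobutenones with alkenyl- and heteroarylstannanes is established (oxidative addition of the allylic α-keto C–Cl bond, copper-assisted transmetalation, reductive elimination at C4 to keep the enone conjugated), and the temperature is held below that of cyclobutenone ring opening.

**Step 10**
Reactants: 15 4-{6-[3-(benzyloxy)-4,5-dimethoxyphenyl]-4-oxo-4H-pyran-3-yl}-2,3-dimethoxycyclobut-2-en-1-one
Product: 18 2-[3-(benzyloxy)-4,5-dimethoxyphenyl]-8-hydroxy-6,7-dimethoxy-4H-chromen-4-one, via dienylketene 16 (not isolated), via cyclohexadienone 17 (not isolated)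
Conditions: toluene (0.02 M, degassed, Ar), 110 °C
Reagents that add atoms: none
Why: Thermal conrotatory 4π opening of the C1–C4 bond of the cyclobutenone gives dienylketene 16, whose ketene carbon closes onto pyranone C6 by disrotatory 6π electrocyclisation to form C8–C8a, and the 8a-H dienone 17 aromatises by tautomerisation to the C8 phenol. The closest known reaction type is the thermal ring expansion of 4-aryl-, 4-heteroaryl- and 4-alkenylcyclobut-2-enones to phenols, the closing sequence of the Danheiser benzannulation. Ring A closes in a thermally allowed 6π-electrocyclic mode to a six-membered carbocycle; no stereocentre is created and the racemic centre of 15 disappears. The step needs the pyranone cis to the ketene terminus, and although outward rotation of the pyranone is probably favoured, ring opening is reversible, so the non-cyclising ketene returns to 15 and material drains through the inward-rotated isomer. Site selectivity is fixed by the substrate, because C6 is the only sp2 C–H carbon next to the attachment point (the other neighbour is the C4 carbonyl carbon). The oxygen pattern follows from the origin of the atoms: the ketene carbonyl becomes the lone free hydroxyl at C8 and the two squarate methoxy groups become the C6 and C7 ethers.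

**Step 11**
Reactants: 18 2-[3-(benzyloxy)-4,5-dimethoxyphenyl]-8-hydroxy-6,7-dimethoxy-4H-chromen-4-one
Product: 19 8-hydroxy-2-(3-hydroxy-4,5-dimethoxyphenyl)-6,7-dimethoxy-4H-chromen-4-one
Conditions: H2 (1 atm), 10 % Pd/C, EtOAc–MeOH, rt
Reagents that add atoms: none
Why: Catalytic hydrogenolysis cleaves the aryl benzyl ether under conditions that normally leave the flavone C2=C3 bond, the carbonyl and the methyl ethers untouched.

**Compound list**

1 | 3-hydroxy-4,5-dimethoxybenzoic acid | COc1cc(C(=O)O)cc(O)c1OC | starting material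
2 | benzyl 3-(benzyloxy)-4,5-dimethoxybenzoate | COc1cc(C(=O)OCc2ccccc2)cc(OCc2ccccc2)c1OC | intermediate
3 | 3-(benzyloxy)-4,5-dimethoxybenzoic acid | COc1cc(C(=O)O)cc(OCc2ccccc2)c1OC | intermediate
4 | 3-(benzyloxy)-4,5-dimethoxybenzoyl chloride | COc1cc(C(Cl)=O)cc(OCc2ccccc2)c1OC | intermediate
5 | (E)-4-methoxybut-3-en-2-one | CO/C=C/C(C)=O | starting material
6 | 3,4-dibromo-4-methoxybutan-2-one (racemic, relative configuration immaterial) | COC(Br)C(Br)C(C)=O | intermediate
7 | (Z)-3-bromo-4-methoxybut-3-en-2-one | CO/C=C(\Br)C(C)=O | intermediate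
8 | lithium (Z)-3-bromo-4-methoxybuta-1,3-dien-2-olate | CO/C=C(\Br)C(=C)[O-].[Li+] | intermediate
9 | (Z)-1-[3-(benzyloxy)-4,5-dimethoxyphenyl]-4-bromo-5-methoxypent-4-ene-1,3-dione | CO/C=C(\Br)C(=O)CC(=O)c1cc(OC)c(OC)c(OCc2ccccc2)c1 | intermediate
10 | 2-[3-(benzyloxy)-4,5-dimethoxyphenyl]-5-bromo-4H-pyran-4-one | O=c1cc(-c2cc(OC)c(OC)c(OCc3ccccc3)c2)occ1Br | intermediate
11 | 2-[3-(benzyloxy)-4,5-dimethoxyphenyl]-5-(trimethylstannyl)-4H-pyran-4-one | C[Sn](C)(C)c1coc(-c2cc(OC)c(OC)c(OCc3ccccc3)c2)cc1=O | intermediate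
12 | dimethyl squarate | COC1=C(OC)C(=O)C1=O | starting material
13 | 4-hydroxy-2,3-dimethoxycyclobut-2-en-1-one (racemic) | COC1=C(OC)C(=O)C1O | intermediate
14 | 4-chloro-2,3-dimethoxycyclobut-2-en-1-one (racemic) | COC1=C(OC)C(=O)C1Cl | intermediate
15 | 4-{6-[3-(benzyloxy)-4,5-dimethoxyphenyl]-4-oxo-4H-pyran-3-yl}-2,3-dimethoxycyclobut-2-en-1-one (racemic) | COC1=C(OC)C(=O)C1c1coc(-c2cc(OC)c(OC)c(OCc3ccccc3)c2)cc1=O | intermediate
16 | (3E)-4-{6-[3-(benzyloxy)-4,5-dimethoxyphenyl]-4-oxo-4H-pyran-3-yl}-2,3-dimethoxybuta-1,3-dien-1-one (pyranone cis to the ketene carbon) | O=C=C(OC)/C(OC)=C\c1coc(-c2cc(OC)c(OC)c(OCc3ccccc3)c2)cc1=O | intermediate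
17 | 2-[3-(benzyloxy)-4,5-dimethoxyphenyl]-6,7-dimethoxy-4H-chromene-4,8(8aH)-dione (racemic keto tautomer) | COC1=C(OC)C(=O)C2OC(-c3cc(OC)c(OC)c(OCc4ccccc4)c3)=CC(=O)C2=C1 | intermediate
18 | 2-[3-(benzyloxy)-4,5-dimethoxyphenyl]-8-hydroxy-6,7-dimethoxy-4H-chromen-4-one | COc1cc2c(=O)cc(-c3cc(OC)c(OC)c(OCc4ccccc4)c3)oc2c(O)c1OC | intermediate
19 | 8-hydroxy-2-(3-hydroxy-4,5-dimethoxyphenyl)-6,7-dimethoxy-4H-chromen-4-one | COc1cc(-c2cc(=O)c3cc(OC)c(OC)c(O)c3o2)cc(O)c1OC | target

**Step count**

Total: 11 steps. Longest linear sequence: 8 steps (1, 2, 4, 5, 6, 9, 10, 11).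

**Steps most likely to fail**

Step 8. The activated C4–O or the C4–Cl bond may ionise with allylic transposition, after which chloride removes a methyl group (collapse to methoxycyclobutenedione), or the chloride may hydrolyse during isolation. Fallback: from 13, acetylation (Ac2O, pyridine, DMAP, 0 °C) gives the more robust 2,3-dimethoxy-4-oxocyclobut-2-en-1-yl acetate F1. F1 is coupled with stannane 11 as an allylic acetate under Pd(0) with LiCl in DMF (Stille coupling of allylic acetates through the same oxocyclobutenyl–palladium species), and the route is rejoined at 15.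

Step 9. Transmetalation of the hindered, electron-poor α-stannyl enone may be slow, so that protodestannylation, homocoupling or decay of the labile chloride wins; warming to compensate would start ring opening early. Fallback: from bromide 10, bromine–magnesium exchange (iPrMgCl·LiCl, THF, −40 °C) gives {6-[3-(benzyloxy)-4,5-dimethoxyphenyl]-4-oxo-4H-pyran-3-yl}magnesium chloride F2. ZnCl2 converts it into the corresponding pyranonylzinc chloride F3, which undergoes Negishi coupling with 14 (Pd2(dba)3, tri(2-furyl)phosphine, THF, 0 °C → rt) and rejoins the route at 15.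

Step 10. Outward rotation of the pyranone may dominate the ring opening, and closure onto the electron-poor, oxygen-bearing C6 may be slow. The ketene could then be consumed by dimerisation or adventitious nucleophiles faster than it recloses, and the electron-rich phenol may oxidise on prolonged heating. Fallback (higher oxidation level at cyclobutenone C4, so that a hydroxyl enforces inward rotation of the pyranone):

- From bromide 10, the magnesium reagent F2 of the preceding fallback is added to dimethyl squarate 12 (THF, −78 °C) to give 4-{6-[3-(benzyloxy)-4,5-dimethoxyphenyl]-4-oxo-4H-pyran-3-yl}-4-hydroxy-2,3-dimethoxycyclobut-2-en-1-one F4.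
- Heating F4 (p-xylene, 138 °C, Ar; Moore rearrangement) gives 2-[3-(benzyloxy)-4,5-dimethoxyphenyl]-5,8-dihydroxy-6,7-dimethoxy-4H-chromen-4-one F5.
- The non-chelated 8-OH is benzylated selectively (BnBr, 1.05 equiv, K2CO3, acetone) to 8-(benzyloxy)-2-[3-(benzyloxy)-4,5-dimethoxyphenyl]-5-hydroxy-6,7-dimethoxy-4H-chromen-4-one F6.
- The chelated 5-OH is converted into the aryl triflate 8-(benzyloxy)-2-[3-(benzyloxy)-4,5-dimethoxyphenyl]-6,7-dimethoxy-4-oxo-4H-chromen-5-yl trifluoromethanesulfonate F7 (Tf2O, pyridine, CH2Cl2, 0 °C).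
- Pd-catalysed formate reduction (Pd(OAc)2, dppf, HCO2H, Et3N, DMF, 70 °C) gives 8-(benzyloxy)-2-[3-(benzyloxy)-4,5-dimethoxyphenyl]-6,7-dimethoxy-4H-chromen-4-one F8.
- Hydrogenolysis of both benzyl ethers (H2, Pd/C) rejoins the route at target 19.

**Further compounds**

F1 | step 8 | 2,3-dimethoxy-4-oxocyclobut-2-en-1-yl acetate (racemic) | CC(=O)OC1C(OC)=C(OC)C1=O
F2 | step 9 | {6-[3-(benzyloxy)-4,5-dimethoxyphenyl]-4-oxo-4H-pyran-3-yl}magnesium chloride | Cl[Mg]c1coc(-c2cc(OC)c(OC)c(OCc3ccccc3)c2)cc1=O
F3 | step 9 | {6-[3-(benzyloxy)-4,5-dimethoxyphenyl]-4-oxo-4H-pyran-3-yl}zinc chloride | Cl[Zn]c1coc(-c2cc(OC)c(OC)c(OCc3ccccc3)c2)cc1=O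
F4 | step 10 | 4-{6-[3-(benzyloxy)-4,5-dimethoxyphenyl]-4-oxo-4H-pyran-3-yl}-4-hydroxy-2,3-dimethoxycyclobut-2-en-1-one (racemic) | COC1=C(OC)C(=O)C1(O)c1coc(-c2cc(OC)c(OC)c(OCc3ccccc3)c2)cc1=O
F5 | step 10 | 2-[3-(benzyloxy)-4,5-dimethoxyphenyl]-5,8-dihydroxy-6,7-dimethoxy-4H-chromen-4-one | COc1c(O)c2c(=O)cc(-c3cc(OC)c(OC)c(OCc4ccccc4)c3)oc2c(O)c1OC
F6 | step 10 | 8-(benzyloxy)-2-[3-(benzyloxy)-4,5-dimethoxyphenyl]-5-hydroxy-6,7-dimethoxy-4H-chromen-4-one | COc1c(O)c2c(=O)cc(-c3cc(OC)c(OC)c(OCc4ccccc4)c3)oc2c(OCc2ccccc2)c1OC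
F7 | step 10 | 8-(benzyloxy)-2-[3-(benzyloxy)-4,5-dimethoxyphenyl]-6,7-dimethoxy-4-oxo-4H-chromen-5-yl trifluoromethanesulfonate | COc1c(OS(=O)(=O)C(F)(F)F)c2c(=O)cc(-c3cc(OC)c(OC)c(OCc4ccccc4)c3)oc2c(OCc2ccccc2)c1OC
F8 | step 10 | 8-(benzyloxy)-2-[3-(benzyloxy)-4,5-dimethoxyphenyl]-6,7-dimethoxy-4H-chromen-4-one | COc1cc2c(=O)cc(-c3cc(OC)c(OC)c(OCc4ccccc4)c3)oc2c(OCc2ccccc2)c1OC
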